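**Retrosynthetic overview**
- Target ⇒ global desilylation and Yamaguchi esterification of the C8 alcohol of a 15‑O‑TBS germacranolide with a pre‑acetylated (3R) side‑chain acid (fragment C, from L‑ascorbic acid).
- Ten‑membered carbocycle first, γ‑lactone second, in one flask: chromium‑mediated intramolecular allylation (C6–C7 bond) of a C6 enal by a C13 allylic bromide, then lactonization of the C6 alkoxide onto the C12 ester.
- The seco bromo‑enal comes from a Morita–Baylis–Hillman reaction of a C7 aldehyde with methyl acrylate, on a chain made by B‑alkyl Suzuki coupling (C1–C2 bond) of fragments A and B.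
- Fragment A (C2–C6, C15): vinylcopper addition to an ynoate from propargyl alcohol fixes the C4=C5 geometry. Fragment B (C1, C7–C10, C14): (R)‑glycidol supplies C8, Negishi carboalumination gives the (E)‑iodoalkene.
- Stereocentres: C8 and C3' from the chiral pool; C6 and C7 are set in the ring closure under control of C8.

Assumption: the SMILES is read as 4'‑O‑acetylcnicin, (6R,7R,8S,3'R), 1(10)E and 4Z (CIP; trans within the ring); germacrane numbering (C1–C15, C1'–C4') is used for atom labels.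

**Fragment A**

Step 1
Reactants: 1 propargyl alcohol
Product: 2 tert‑butyldimethyl(prop‑2‑yn‑1‑yloxy)silane
Conditions: TBSCl, imidazole, CH2Cl2, 0 °C to rt
Reagents that add atoms: tert‑butyldimethylsilyl chloride, CC(C)(C)[Si](C)(C)Cl
Why: Imidazole‑promoted silyl ether formation on a primary alcohol; no stereocentre is involved.

Step 2
Reactants: 2 tert‑butyldimethyl(prop‑2‑yn‑1‑yloxy)silane
Product: 4 methyl 4‑[(tert‑butyldimethylsilyl)oxy]but‑2‑ynoate, via lithium acetylide 3 (not isolated)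
Conditions: n‑BuLi, THF, −78 °C; then ClCO2Me, −78 to 0 °C
Reagents that add atoms: methyl chloroformate, COC(=O)Cl
Why: Deprotonation of the terminal alkyne and C‑acylation of the acetylide with the chloroformate gives the ynoate (C6 is introduced here).

Step 3
Reactants: 4 methyl 4‑[(tert‑butyldimethylsilyl)oxy]but‑2‑ynoate
Product: 5 methyl (2Z)‑3‑{[(tert‑butyldimethylsilyl)oxy]methyl}penta‑2,4‑dienoate
Conditions: CH2=CHMgBr, CuBr·SMe2 (1:1, 1.5 equiv), THF, −78 °C; MeOH then aq. NH4Cl at −78 °C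
Reagents that add atoms: vinylmagnesium bromide, C=C[Mg]Br
Why: Organocopper conjugate addition (syn‑carbocupration) to the ynoate and protonation of the alkenylcopper with retention at −78 °C place vinyl and H cis, so CO2Me ends up cis to CH2OTBS, which is the C4=C5 geometry of the target.

Step 4
Reactants: 5 methyl (2Z)‑3‑{[(tert‑butyldimethylsilyl)oxy]methyl}penta‑2,4‑dienoate
Product: 6 (2Z)‑3‑{[(tert‑butyldimethylsilyl)oxy]methyl}penta‑2,4‑dien‑1‑ol
Conditions: i‑Bu2AlH (2.5 equiv), CH2Cl2, −78 °C; aq. KNaC4H4O6 work‑up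
Reagents that add atoms: none
Why: 1,2‑Reduction of the ester by the aluminium hydride at low temperature leaves the diene and its geometry untouched.

Step 5
Reactants: 6 (2Z)‑3‑{[(tert‑butyldimethylsilyl)oxy]methyl}penta‑2,4‑dien‑1‑ol
Product: 7 (3Z)‑3‑{[(tert‑butyldimethylsilyl)oxy]methyl}‑5‑[(triethylsilyl)oxy]penta‑1,3‑diene
Conditions: TESCl, imidazole, CH2Cl2, 0 °C
Reagents that add atoms: chlorotriethylsilane, CC[Si](CC)(CC)Cl
Why: Silyl ether formation; the primary TES ether at C6 can later be removed in the presence of the primary TBS ether at C15.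

**Fragment B**

Step 6
Reactants: 8 (R)‑glycidol
Product: 9 (2S)‑pent‑4‑yne‑1,2‑diol
Conditions: LiC≡CH·H2NCH2CH2NH2 (3 equiv), DMSO, 0 °C to rt; H2O
Reagents that add atoms: lithium acetylide–ethylenediamine complex, [Li]C#C.NCCN
Why: SN2 opening of the epoxide at its terminal carbon by acetylide leaves the C–O bond of the stereocentre intact, so (R)‑glycidol gives the (S)‑diol (descriptor change by CIP priority only), which becomes C8.

Step 7
Reactants: 9 (2S)‑pent‑4‑yne‑1,2‑diol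
Product: 10 (4S)‑2‑(4‑methoxyphenyl)‑4‑(prop‑2‑yn‑1‑yl)‑1,3‑dioxolane
Conditions: 4‑MeOC6H4CH(OMe)2, PPTS (cat.), CH2Cl2, rt
Reagents that add atoms: 4‑methoxybenzaldehyde dimethyl acetal, COc1ccc(C(OC)OC)cc1
Why: Acid‑catalysed transacetalization gives the five‑membered p‑methoxybenzylidene acetal (acetal epimers are inconsequential).

Step 8
Reactants: 10 (4S)‑2‑(4‑methoxyphenyl)‑4‑(prop‑2‑yn‑1‑yl)‑1,3‑dioxolane
Product: 11 (2S)‑2‑[(4‑methoxybenzyl)oxy]pent‑4‑yn‑1‑ol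
Conditions: i‑Bu2AlH (3 equiv), CH2Cl2, −78 to 0 °C
Reagents that add atoms: none
Why: Regioselective reductive acetal opening: aluminium binds the less hindered primary oxygen, hydride goes to the acetal carbon, and the PMB group stays on the secondary (C8) oxygen.

Step 9
Reactants: 11 (2S)‑2‑[(4‑methoxybenzyl)oxy]pent‑4‑yn‑1‑ol
Product: 13 (2S,4E)‑5‑iodo‑2‑[(4‑methoxybenzyl)oxy]‑4‑methylpent‑4‑en‑1‑ol, via alkenyldimethylalane 12 (not isolated)
Conditions: AlMe3 (3.5 equiv), Cp2ZrCl2 (0.3 equiv), CH2Cl2, 0 °C to rt; then I2, THF, −30 to 0 °C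
Reagents that add atoms: trimethylaluminium, C[Al](C)C; iodine, II
Why: Negishi zirconium‑catalysed carboalumination adds Me (to C10) and Al (to C1) syn across the alkyne, and iodinolysis with retention gives the (E)‑iodoalkene.

**Fragment union and ring closure**

Step 10
Reactants: 7 (3Z)‑3‑{[(tert‑butyldimethylsilyl)oxy]methyl}‑5‑[(triethylsilyl)oxy]penta‑1,3‑diene; 13 (2S,4E)‑5‑iodo‑2‑[(4‑methoxybenzyl)oxy]‑4‑methylpent‑4‑en‑1‑ol
Product: 15 (2S,4E,8Z)‑8‑{[(tert‑butyldimethylsilyl)oxy]methyl}‑2‑[(4‑methoxybenzyl)oxy]‑4‑methyl‑10‑[(triethylsilyl)oxy]deca‑4,8‑dien‑1‑ol, via B‑alkyl‑9‑BBN 14 (not isolated)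
Conditions: 9‑BBN, THF, 0 °C to rt; then 13, Pd(dppf)Cl2 (5 mol %), AsPh3, Cs2CO3, DMF/THF/H2O, rt
Reagents that add atoms: none
Why: 9‑BBN adds anti‑Markovnikov to the only monosubstituted alkene of the diene, and the B‑alkyl Suzuki–Miyaura coupling joins C2 to C1 with retention of the (E)‑iodoalkene geometry.

Step 11
Reactants: 15 coupled primary alcohol
Product: 16 (2S,4E,8Z)‑8‑{[(tert‑butyldimethylsilyl)oxy]methyl}‑2‑[(4‑methoxybenzyl)oxy]‑4‑methyl‑10‑[(triethylsilyl)oxy]deca‑4,8‑dienal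
Conditions: Dess–Martin periodinane, pyridine, CH2Cl2, 0 °C to rt
Reagents that add atoms: none
Why: Dess–Martin oxidation gives the α‑alkoxy aldehyde under neutral, non‑epimerizing conditions; it is used crude.

Step 12
Reactants: 16 α‑alkoxy aldehyde; 17 methyl acrylate
Product: 18 methyl (4S,6E,10Z)‑10‑{[(tert‑butyldimethylsilyl)oxy]methyl}‑3‑hydroxy‑4‑[(4‑methoxybenzyl)oxy]‑6‑methyl‑2‑methylidene‑12‑[(triethylsilyl)oxy]dodeca‑6,10‑dienoate (C3 epimers)
Conditions: DABCO (1 equiv), neat methyl acrylate (20 equiv), rt, 4–6 d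
Reagents that add atoms: none
Why: Morita–Baylis–Hillman reaction: DABCO adds to the acrylate and the zwitterionic enolate attacks the activated α‑alkoxy aldehyde; the new C7 carbinol centre forms as a mixture, which is erased when C7 becomes sp2 in step 15.

Step 13
Reactants: 18 Morita–Baylis–Hillman adduct
Product: 19 methyl (4S,6E,10Z)‑10‑{[(tert‑butyldimethylsilyl)oxy]methyl}‑3,12‑dihydroxy‑4‑[(4‑methoxybenzyl)oxy]‑6‑methyl‑2‑methylidenedodeca‑6,10‑dienoate
Conditions: PPTS (0.2 equiv), MeOH/CH2Cl2 (1:1), 0 °C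
Reagents that add atoms: none
Why: Mild acid methanolysis cleaves the primary TES ether roughly a hundred times faster than the primary TBS ether.

Step 14
Reactants: 19 diol
Product: 20 methyl (4S,6E,10Z)‑10‑{[(tert‑butyldimethylsilyl)oxy]methyl}‑3‑hydroxy‑4‑[(4‑methoxybenzyl)oxy]‑6‑methyl‑2‑methylidene‑12‑oxododeca‑6,10‑dienoate
Conditions: TEMPO (10 mol %), PhI(OAc)2, CH2Cl2, rt
Reagents that add atoms: none
Why: Oxoammonium (TEMPO) oxidation is selective for the primary allylic alcohol over the hindered, electron‑poor secondary allylic alcohol and keeps the enal geometry.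

Step 15
Reactants: 20 hydroxy enal
Product: 21 methyl (2Z,4S,6E,10Z)‑2‑(bromomethyl)‑10‑{[(tert‑butyldimethylsilyl)oxy]methyl}‑4‑[(4‑methoxybenzyl)oxy]‑6‑methyl‑12‑oxododeca‑2,6,10‑trienoate
Conditions: NBS, Me2S, CH2Cl2, −20 to 0 °C
Reagents that add atoms: N‑bromosuccinimide, BrN1C(=O)CCC1=O
Why: Corey–Kim‑type activation of the allylic alcohol as an alkoxysulfonium salt followed by SN2' attack of bromide gives the thermodynamically preferred (Z)‑2‑(bromomethyl)enoate.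

Step 16
Reactants: 21 seco bromo‑enal
Product: 24 (3aR,4S,6E,10Z,11aR)‑10‑{[(tert‑butyldimethylsilyl)oxy]methyl}‑4‑[(4‑methoxybenzyl)oxy]‑6‑methyl‑3‑methylidene‑3a,4,5,8,9,11a‑hexahydrocyclodeca[b]furan‑2(3H)‑one, via allylchromium dichloride 22 (not isolated), via seco hydroxy ester 23 (not isolated)
Conditions: CrCl2 (10 equiv), THF, rt, syringe‑pump addition of 21 (final 2 mM); aq. work‑up
Reagents that add atoms: none
Why: Nozaki–Hiyama–Kishi‑type macrocyclization: divalent chromium inserts into the allylic C–Br bond and the allylchromium attacks the enal through C7 in a chair‑like, product‑like transition state with the C8 OPMB group pseudo‑equatorial on the forming E,E‑cyclodecadiene, so C6–O and C7–C11 are set anti (6R,7R from 8S) and the C6 alkoxide closes the trans‑fused α‑methylene‑γ‑lactone with loss of methanol.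

Step 17
Reactants: 24 PMB‑protected macrolactone
Product: 25 (3aR,4S,6E,10Z,11aR)‑10‑{[(tert‑butyldimethylsilyl)oxy]methyl}‑4‑hydroxy‑6‑methyl‑3‑methylidene‑3a,4,5,8,9,11a‑hexahydrocyclodeca[b]furan‑2(3H)‑one
Conditions: DDQ, CH2Cl2/pH 7 buffer (10:1), 0 °C to rt
Reagents that add atoms: none
Why: Oxidative cleavage of the electron‑rich PMB ether by DDQ frees the C8 hydroxyl under neutral conditions that spare the silyl ether, the methylene lactone and the diene.

**Fragment C (side‑chain acid)**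

Step 18
Reactants: 26 5,6‑O‑isopropylidene‑L‑ascorbic acid
Product: 28 allyl (2R)‑2‑[(4S)‑2,2‑dimethyl‑1,3‑dioxolan‑4‑yl]‑2‑hydroxyacetate, via potassium threonate acetonide 27 (not isolated)
Conditions: 30 % H2O2, K2CO3, H2O, 0 °C to rt; evaporate; then allyl bromide, DMF, rt to 40 °C
Reagents that add atoms: hydrogen peroxide, OO; allyl bromide, C=CCBr
Why: Alkaline peroxide cleaves the C2–C3 ene‑diol of the ascorbate to the threonate carboxylate, which is O‑alkylated by allyl bromide; C5 of ascorbic acid is untouched and becomes C3' of the side chain.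

Step 19
Reactants: 28 allyl 3,4‑O‑isopropylidene‑L‑threonate
Product: 29 allyl 2‑[(4S)‑2,2‑dimethyl‑1,3‑dioxolan‑4‑yl]‑2‑oxoacetate
Conditions: Dess–Martin periodinane, CH2Cl2, rt
Reagents that add atoms: none
Why: Dess–Martin oxidation of the α‑hydroxy ester to the α‑keto ester under neutral conditions keeps the adjacent dioxolane stereocentre intact.

Step 20
Reactants: 29 α‑keto ester
Product: 30 allyl 2‑[(4R)‑2,2‑dimethyl‑1,3‑dioxolan‑4‑yl]prop‑2‑enoate
Conditions: Ph3PCH3Br, KN(SiMe3)2, THF, 0 °C; then 29 (1.0 equiv ylide), −78 to 0 °C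
Reagents that add atoms: methyltriphenylphosphonium bromide, C[P+](c1ccccc1)(c1ccccc1)c1ccccc1.[Br-]
Why: Wittig methylenation of the very electrophilic ketone carbonyl is fast at −78 °C, which outruns enolization toward the stereocentre (its descriptor changes from S to R by CIP priority only).

Step 21
Reactants: 30 acetonide acrylate
Product: 31 allyl (3R)‑3,4‑dihydroxy‑2‑methylidenebutanoate
Conditions: AcOH/H2O (4:1), rt; concentrate cold and use at once
Reagents that add atoms: none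
Why: Acid‑catalysed acetal hydrolysis frees the diol, which is carried on immediately to avoid lactonization onto the allyl ester.

Step 22
Reactants: 31 diol
Product: 32 allyl (3R)‑4‑acetoxy‑3‑hydroxy‑2‑methylidenebutanoate
Conditions: AcCl (1.05 equiv), 2,4,6‑collidine, CH2Cl2, −78 °C
Reagents that add atoms: acetyl chloride, CC(=O)Cl
Why: Kinetically selective acylation of the primary hydroxyl of a 1,2‑diol with acetyl chloride and a hindered pyridine base at low temperature.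

Step 23
Reactants: 32 monoacetate
Product: 33 allyl (3R)‑4‑acetoxy‑3‑[(tert‑butyldimethylsilyl)oxy]‑2‑methylidenebutanoate
Conditions: TBSOTf, 2,6‑lutidine, CH2Cl2, −78 °C
Reagents that add atoms: tert‑butyldimethylsilyl triflate, CC(C)(C)[Si](C)(C)OS(=O)(=O)C(F)(F)F
Why: Silylation with the silyl triflate is fast at −78 °C, so the secondary hydroxyl is capped before any 1,2‑acetyl migration can occur.

Step 24
Reactants: 33 allyl ester
Product: 34 (3R)‑4‑acetoxy‑3‑[(tert‑butyldimethylsilyl)oxy]‑2‑methylidenebutanoic acid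
Conditions: Pd(PPh3)4 (5 mol %), N‑methylaniline, THF, rt
Reagents that add atoms: none
Why: Tsuji–Trost deallylation: zerovalent palladium ionizes the allyl ester and the weakly nucleophilic aniline traps the allyl group, leaving the acetate, silyl ether and acrylate untouched.

**Endgame**

Step 25
Reactants: 25 C8 alcohol; 34 side‑chain acid
Product: 36 (3aR,4S,6E,10Z,11aR)‑10‑{[(tert‑butyldimethylsilyl)oxy]methyl}‑6‑methyl‑3‑methylidene‑2‑oxo‑2,3,3a,4,5,8,9,11a‑octahydrocyclodeca[b]furan‑4‑yl (3R)‑4‑acetoxy‑3‑[(tert‑butyldimethylsilyl)oxy]‑2‑methylidenebutanoate, via mixed trichlorobenzoic anhydride 35 (not isolated)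
Conditions: 34, 2,4,6‑trichlorobenzoyl chloride, Et3N, toluene, rt; then 25, DMAP, toluene, rt
Reagents that add atoms: none
Why: Yamaguchi esterification: DMAP attacks the mixed anhydride at the less hindered acrylic carbonyl and the acylpyridinium acylates the secondary C8 hydroxyl without touching any stereocentre.

Step 26
Reactants: 36 bis‑silyl ester
Product: 37 4'‑O‑acetylcnicin (target)
Conditions: HF·pyridine, pyridine, THF, 0 °C to rt
Reagents that add atoms: none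
Why: Fluoride‑driven cleavage of both Si–O bonds under mildly acidic, non‑nucleophilic conditions leaves the acetate in place and spares the two Michael acceptors and the cyclodecadiene.

**Compound list**
1 | propargyl alcohol | C#CCO | starting material
2 | tert‑butyldimethyl(prop‑2‑yn‑1‑yloxy)silane | C#CCO[Si](C)(C)C(C)(C)C | intermediate
3 | lithium acetylide of 2 | [Li]C#CCO[Si](C)(C)C(C)(C)C | intermediate
4 | methyl 4‑[(tert‑butyldimethylsilyl)oxy]but‑2‑ynoate | COC(=O)C#CCO[Si](C)(C)C(C)(C)C | intermediate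
5 | methyl (2Z)‑3‑{[(tert‑butyldimethylsilyl)oxy]methyl}penta‑2,4‑dienoate | COC(=O)/C=C(\CO[Si](C)(C)C(C)(C)C)C=C | intermediate
6 | (2Z)‑3‑{[(tert‑butyldimethylsilyl)oxy]methyl}penta‑2,4‑dien‑1‑ol | OC/C=C(\CO[Si](C)(C)C(C)(C)C)C=C | intermediate
7 | (3Z)‑3‑{[(tert‑butyldimethylsilyl)oxy]methyl}‑5‑[(triethylsilyl)oxy]penta‑1,3‑diene | CC[Si](CC)(CC)OC/C=C(\CO[Si](C)(C)C(C)(C)C)C=C | intermediate
8 | (R)‑glycidol | OC[C@@H]1CO1 | starting material
9 | (2S)‑pent‑4‑yne‑1,2‑diol | OC[C@@H](O)CC#C | intermediate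
10 | (4S)‑2‑(4‑methoxyphenyl)‑4‑(prop‑2‑yn‑1‑yl)‑1,3‑dioxolane (acetal epimers) | C#CC[C@H]1COC(c2ccc(OC)cc2)O1 | intermediate
11 | (2S)‑2‑[(4‑methoxybenzyl)oxy]pent‑4‑yn‑1‑ol | OC[C@@H](OCc1ccc(OC)cc1)CC#C | intermediate
12 | (E)‑alkenyldimethylalane from 11 (O‑bound as dimethylaluminium alkoxide) | C[Al](C)OC[C@@H](OCc1ccc(OC)cc1)C/C(C)=C/[Al](C)C | intermediate
13 | (2S,4E)‑5‑iodo‑2‑[(4‑methoxybenzyl)oxy]‑4‑methylpent‑4‑en‑1‑ol | OC[C@@H](OCc1ccc(OC)cc1)C/C(C)=C/I | intermediate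
14 | 9‑[(3Z)‑3‑{[(tert‑butyldimethylsilyl)oxy]methyl}‑5‑[(triethylsilyl)oxy]pent‑3‑en‑1‑yl]‑9‑borabicyclo[3.3.1]nonane | CC[Si](CC)(CC)OC/C=C(\CO[Si](C)(C)C(C)(C)C)CCB1C2CCCC1CCC2 | intermediate
15 | (2S,4E,8Z)‑8‑{[(tert‑butyldimethylsilyl)oxy]methyl}‑2‑[(4‑methoxybenzyl)oxy]‑4‑methyl‑10‑[(triethylsilyl)oxy]deca‑4,8‑dien‑1‑ol | CC[Si](CC)(CC)OC/C=C(\CO[Si](C)(C)C(C)(C)C)CC/C=C(\C)C[C@H](OCc1ccc(OC)cc1)CO | intermediate
16 | (2S,4E,8Z)‑8‑{[(tert‑butyldimethylsilyl)oxy]methyl}‑2‑[(4‑methoxybenzyl)oxy]‑4‑methyl‑10‑[(triethylsilyl)oxy]deca‑4,8‑dienal | CC[Si](CC)(CC)OC/C=C(\CO[Si](C)(C)C(C)(C)C)CC/C=C(\C)C[C@H](OCc1ccc(OC)cc1)C=O | intermediate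
17 | methyl acrylate | C=CC(=O)OC | starting material
18 | methyl (4S,6E,10Z)‑10‑{[(tert‑butyldimethylsilyl)oxy]methyl}‑3‑hydroxy‑4‑[(4‑methoxybenzyl)oxy]‑6‑methyl‑2‑methylidene‑12‑[(triethylsilyl)oxy]dodeca‑6,10‑dienoate (C3 epimers) | CC[Si](CC)(CC)OC/C=C(\CO[Si](C)(C)C(C)(C)C)CC/C=C(\C)C[C@H](OCc1ccc(OC)cc1)C(O)C(=C)C(=O)OC | intermediate
19 | methyl (4S,6E,10Z)‑10‑{[(tert‑butyldimethylsilyl)oxy]methyl}‑3,12‑dihydroxy‑4‑[(4‑methoxybenzyl)oxy]‑6‑methyl‑2‑methylidenedodeca‑6,10‑dienoate (C3 epimers) | OC/C=C(\CO[Si](C)(C)C(C)(C)C)CC/C=C(\C)C[C@H](OCc1ccc(OC)cc1)C(O)C(=C)C(=O)OC | intermediate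
20 | methyl (4S,6E,10Z)‑10‑{[(tert‑butyldimethylsilyl)oxy]methyl}‑3‑hydroxy‑4‑[(4‑methoxybenzyl)oxy]‑6‑methyl‑2‑methylidene‑12‑oxododeca‑6,10‑dienoate (C3 epimers) | O=C/C=C(\CO[Si](C)(C)C(C)(C)C)CC/C=C(\C)C[C@H](OCc1ccc(OC)cc1)C(O)C(=C)C(=O)OC | intermediate
21 | methyl (2Z,4S,6E,10Z)‑2‑(bromomethyl)‑10‑{[(tert‑butyldimethylsilyl)oxy]methyl}‑4‑[(4‑methoxybenzyl)oxy]‑6‑methyl‑12‑oxododeca‑2,6,10‑trienoate | O=C/C=C(\CO[Si](C)(C)C(C)(C)C)CC/C=C(\C)C[C@H](OCc1ccc(OC)cc1)/C=C(\CBr)C(=O)OC | intermediate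
22 | allylchromium dichloride from 21 (trivalent chromium bound at C13) | O=C/C=C(\CO[Si](C)(C)C(C)(C)C)CC/C=C(\C)C[C@H](OCc1ccc(OC)cc1)/C=C(\C[Cr](Cl)Cl)C(=O)OC | intermediate
23 | methyl 2‑[(1S,2R,3Z,7E,10S)‑4‑{[(tert‑butyldimethylsilyl)oxy]methyl}‑2‑hydroxy‑10‑[(4‑methoxybenzyl)oxy]‑8‑methylcyclodeca‑3,7‑dien‑1‑yl]prop‑2‑enoate | COC(=O)C(=C)[C@H]1[C@H](O)/C=C(\CO[Si](C)(C)C(C)(C)C)CC/C=C(\C)C[C@@H]1OCc1ccc(OC)cc1 | intermediate
24 | (3aR,4S,6E,10Z,11aR)‑10‑{[(tert‑butyldimethylsilyl)oxy]methyl}‑4‑[(4‑methoxybenzyl)oxy]‑6‑methyl‑3‑methylidene‑3a,4,5,8,9,11a‑hexahydrocyclodeca[b]furan‑2(3H)‑one | C=C1C(=O)O[C@@H]2/C=C(\CO[Si](C)(C)C(C)(C)C)CC/C=C(\C)C[C@H](OCc3ccc(OC)cc3)[C@@H]12 | intermediate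
25 | (3aR,4S,6E,10Z,11aR)‑10‑{[(tert‑butyldimethylsilyl)oxy]methyl}‑4‑hydroxy‑6‑methyl‑3‑methylidene‑3a,4,5,8,9,11a‑hexahydrocyclodeca[b]furan‑2(3H)‑one | C=C1C(=O)O[C@@H]2/C=C(\CO[Si](C)(C)C(C)(C)C)CC/C=C(\C)C[C@H](O)[C@@H]12 | intermediate
26 | 5,6‑O‑isopropylidene‑L‑ascorbic acid | CC1(C)OC[C@H](O1)[C@H]2OC(=O)C(O)=C2O | starting material
27 | potassium (2R)‑2‑[(4S)‑2,2‑dimethyl‑1,3‑dioxolan‑4‑yl]‑2‑hydroxyacetate | [K+].[O-]C(=O)[C@H](O)[C@@H]1COC(C)(C)O1 | intermediate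
28 | allyl (2R)‑2‑[(4S)‑2,2‑dimethyl‑1,3‑dioxolan‑4‑yl]‑2‑hydroxyacetate | C=CCOC(=O)[C@H](O)[C@@H]1COC(C)(C)O1 | intermediate
29 | allyl 2‑[(4S)‑2,2‑dimethyl‑1,3‑dioxolan‑4‑yl]‑2‑oxoacetate | C=CCOC(=O)C(=O)[C@@H]1COC(C)(C)O1 | intermediate
30 | allyl 2‑[(4R)‑2,2‑dimethyl‑1,3‑dioxolan‑4‑yl]prop‑2‑enoate | C=CCOC(=O)C(=C)[C@@H]1COC(C)(C)O1 | intermediate
31 | allyl (3R)‑3,4‑dihydroxy‑2‑methylidenebutanoate | C=CCOC(=O)C(=C)[C@@H](O)CO | intermediate
32 | allyl (3R)‑4‑acetoxy‑3‑hydroxy‑2‑methylidenebutanoate | C=CCOC(=O)C(=C)[C@@H](O)COC(C)=O | intermediate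
33 | allyl (3R)‑4‑acetoxy‑3‑[(tert‑butyldimethylsilyl)oxy]‑2‑methylidenebutanoate | C=CCOC(=O)C(=C)[C@@H](O[Si](C)(C)C(C)(C)C)COC(C)=O | intermediate
34 | (3R)‑4‑acetoxy‑3‑[(tert‑butyldimethylsilyl)oxy]‑2‑methylidenebutanoic acid | OC(=O)C(=C)[C@@H](O[Si](C)(C)C(C)(C)C)COC(C)=O | intermediate
35 | mixed anhydride of 34 and 2,4,6‑trichlorobenzoic acid | O=C(OC(=O)C(=C)[C@@H](O[Si](C)(C)C(C)(C)C)COC(C)=O)c1c(Cl)cc(Cl)cc1Cl | intermediate
36 | (3aR,4S,6E,10Z,11aR)‑10‑{[(tert‑butyldimethylsilyl)oxy]methyl}‑6‑methyl‑3‑methylidene‑2‑oxo‑2,3,3a,4,5,8,9,11a‑octahydrocyclodeca[b]furan‑4‑yl (3R)‑4‑acetoxy‑3‑[(tert‑butyldimethylsilyl)oxy]‑2‑methylidenebutanoate | C=C1C(=O)O[C@@H]2/C=C(\CO[Si](C)(C)C(C)(C)C)CC/C=C(\C)C[C@H](OC(=O)C(=C)[C@@H](O[Si](C)(C)C(C)(C)C)COC(C)=O)[C@@H]12 | intermediate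
37 | (3aR,4S,6E,10Z,11aR)‑10‑(hydroxymethyl)‑6‑methyl‑3‑methylidene‑2‑oxo‑2,3,3a,4,5,8,9,11a‑octahydrocyclodeca[b]furan‑4‑yl (3R)‑4‑acetoxy‑3‑hydroxy‑2‑methylidenebutanoate (4'‑O‑acetylcnicin) | C=C1C(=O)O[C@@H]2/C=C(\CO)CC/C=C(\C)C[C@H](OC(=O)C(=C)[C@@H](O)COC(C)=O)[C@@H]12 | target

**Step count and risks**

Total steps: 26. Longest linear sequence: 15 steps (1–5, 10–17, 25, 26). Fragment B adds 4 steps and fragment C adds 7 steps in parallel.

Most likely to fail, 1: step 16, the ten‑membered ring closure. The risks are oligomerization and the wrong C6/C7 pair, since the sense of induction from C8 is argued and not proven. Fallback: leave the route at hydroxy enal 20 and acetylate it (Ac2O, pyridine, 0 °C) to allylic acetate F1. A zerovalent palladium umpolung (Pd(PPh3)4 10 mol %, Et2Zn, THF, syringe pump, rt) then ionizes the acetate to a π‑allylpalladium species, which is transmetalated to an allylzinc nucleophile. This adds to the enal through C7 without any isolated allylic bromide or stoichiometric chromium. The zinc alkoxide of 23 lactonizes and the route is rejoined at macrolactone 24.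

Most likely to fail, 2: step 12, the Morita–Baylis–Hillman reaction. It is slow on a long‑chain aldehyde, and days with an amine base can erode the C8 centre of aldehyde 16. Fallback: set out from aldehyde 16 and replace the amine‑catalysed process by a stoichiometric vinylmetal addition. Conjugate hydroalumination of methyl propiolate (i‑Bu2AlH, N‑methylmorpholine N‑oxide, THF, 0 °C) gives methyl 2‑(diisobutylalumanyl)acrylate F2. F2 adds 1,2 to 16 at −78 to 0 °C under non‑basic conditions and, after aqueous work‑up, returns the route at adduct 18.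

Most likely to fail, 3: step 10, the one‑pot hydroboration and B‑alkyl Suzuki coupling. The risks are imperfect regiocontrol on the conjugated diene and slow transmetalation of the hindered borane. Fallback: set out from diene 7, hydroborate as before but work up oxidatively (NaOH, H2O2) to homoallylic alcohol F3, which can be purified. Iodination (I2, PPh3, imidazole, CH2Cl2, 0 °C) gives primary iodide F4, and zinc insertion (Zn dust, LiCl, THF, 40 °C) gives alkylzinc iodide F5. Negishi coupling of F5 with vinyl iodide 13 (Pd(dppf)Cl2 5 mol %, THF, rt, slow addition of excess zinc reagent so that the free hydroxyl is tolerated) comes back to the route at alcohol 15.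

**Further compounds**
F1 | step 16 | methyl (4S,6E,10Z)‑3‑acetoxy‑10‑{[(tert‑butyldimethylsilyl)oxy]methyl}‑4‑[(4‑methoxybenzyl)oxy]‑6‑methyl‑2‑methylidene‑12‑oxododeca‑6,10‑dienoate | O=C/C=C(\CO[Si](C)(C)C(C)(C)C)CC/C=C(\C)C[C@H](OCc1ccc(OC)cc1)C(OC(C)=O)C(=C)C(=O)OC
F2 | step 12 | methyl 2‑(diisobutylalumanyl)prop‑2‑enoate | C=C(C(=O)OC)[Al](CC(C)C)CC(C)C
F3 | step 10 | (3Z)‑3‑{[(tert‑butyldimethylsilyl)oxy]methyl}‑5‑[(triethylsilyl)oxy]pent‑3‑en‑1‑ol | CC[Si](CC)(CC)OC/C=C(\CO[Si](C)(C)C(C)(C)C)CCO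
F4 | step 10 | tert‑butyl{[(2Z)‑2‑(2‑iodoethyl)‑4‑[(triethylsilyl)oxy]but‑2‑en‑1‑yl]oxy}dimethylsilane | CC[Si](CC)(CC)OC/C=C(\CO[Si](C)(C)C(C)(C)C)CCI
F5 | step 10 | {(3Z)‑3‑{[(tert‑butyldimethylsilyl)oxy]methyl}‑5‑[(triethylsilyl)oxy]pent‑3‑en‑1‑yl}zinc iodide | CC[Si](CC)(CC)OC/C=C(\CO[Si](C)(C)C(C)(C)C)CC[Zn]I
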